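**Retrosynthetic overview**
- Glycyrdione A is an open-chain 1,3-diketone between ring A (2,4-dihydroxy-5-prenylphenyl) and ring B (4-hydroxy-3-prenylphenyl). No ring is formed in the route; both benzene rings come from the starting materials.
- Feature used: the carbonyl carbon attached to C1 of ring B sits between that aryl carbon and the central CH2. It is traced back to carbon monoxide, which cuts the aryl–C(=O) bond (to a ring B aryl iodide) and the C(=O)–CH2 bond (to the acetyl methyl of a ring A ketone).
- Ring B iodide: ortho-C-prenylation of 4-iodophenol, then silylation. Ring A ketone: silylation of 5-bromo-2,4-dihydroxyacetophenone, then a base-free Stille prenylation.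
- All three phenols are carried as triisopropylsilyl ethers. An ortho silyl ether next to a ketone enolate must not migrate to the enolate oxygen, and the bulkier silicon resists this; buffered fluoride removes all three at the end without acid.

Key step: step 5

Remark on the chemistry: the silylated diketone and the target are named and written as diketo tautomers, although both should exist mainly as chelated enols.

**Step 1**
Reactants: 1 4-iodophenol; 2 prenyl bromide (1-bromo-3-methylbut-2-ene)
Product: 4 4-iodo-2-(3-methylbut-2-en-1-yl)phenol, via sodium 4-iodophenoxide 3 (not isolated)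
Conditions: NaH, toluene, 0 °C to rt; then 2, rt
Reagents that add atoms: none
Why: In a non-polar solvent the tightly aggregated sodium phenoxide is shielded at oxygen and is alkylated at the ortho carbon (ortho-C-prenylation of a phenoxide), with iodine blocking the para position.

**Step 2**
Reactants: 4 4-iodo-2-(3-methylbut-2-en-1-yl)phenol
Product: 5 triisopropyl[4-iodo-2-(3-methylbut-2-en-1-yl)phenoxy]silane (ring B iodide)
Conditions: i-Pr3SiCl, imidazole, DMF, rt
Reagents that add atoms: triisopropylsilyl chloride, CC(C)[Si](Cl)(C(C)C)C(C)C
Why: Imidazole-promoted silyl ether formation on a phenol is routine, and the aryl iodide and the trisubstituted alkene are inert to it.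

**Step 3**
Reactants: 6 1-(5-bromo-2,4-dihydroxyphenyl)ethanone
Product: 7 1-[5-bromo-2,4-bis(triisopropylsilyloxy)phenyl]ethanone
Conditions: i-Pr3SiCl (2.5 equiv), imidazole, DMAP (cat.), DMF, 50 °C
Reagents that add atoms: triisopropylsilyl chloride, CC(C)[Si](Cl)(C(C)C)C(C)C
Why: Silylation of both phenols with imidazole and DMAP should go to completion on gentle warming, which overcomes the hydrogen bond of the 2-hydroxy group to the acetyl carbonyl, while the methyl ketone is not enolised by these weak bases.

**Step 4**
Reactants: 7 1-[5-bromo-2,4-bis(triisopropylsilyloxy)phenyl]ethanone; 8 tributyl(3-methylbut-2-en-1-yl)stannane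
Product: 9 1-[5-(3-methylbut-2-en-1-yl)-2,4-bis(triisopropylsilyloxy)phenyl]ethanone (ring A ketone)
Conditions: Pd(PPh3)4 (5 mol%), toluene, 100 °C
Reagents that add atoms: none
Why: Stille coupling of an aryl bromide with an allylic stannane runs without base, so the aryl silyl ethers and the methyl ketone survive, and reductive elimination at the unsubstituted CH2 terminus of the prenyl–palladium species should give the linear prenyl group.

**Step 5**
Reactants: 5 triisopropyl[4-iodo-2-(3-methylbut-2-en-1-yl)phenoxy]silane; 9 1-[5-(3-methylbut-2-en-1-yl)-2,4-bis(triisopropylsilyloxy)phenyl]ethanone; 10 carbon monoxide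
Product: 13 1-[5-(3-methylbut-2-en-1-yl)-2,4-bis(triisopropylsilyloxy)phenyl]-3-[3-(3-methylbut-2-en-1-yl)-4-(triisopropylsilyloxy)phenyl]propane-1,3-dione (tris(triisopropylsilyl) ether of glycyrdione A), via ring A sodium enolate 11 (not isolated), via sodium diketonate 12 (not isolated)
Conditions: 9 (2 equiv), NaN(SiMe3)2 (2 equiv), THF, 0 °C; then 5, Pd(dba)2 (5 mol%), 1,3-bis(diphenylphosphino)propane (5 mol%), CO (1 atm), THF, 60 °C; aq NH4Cl
Reagents that add atoms: none
Why: Iodide 5 adds oxidatively to zerovalent palladium bearing the bidentate phosphine, CO inserts into the electron-rich aryl–palladium bond to give an aroyl complex of divalent palladium, enolate 11 displaces iodide, and C–C reductive elimination joins the new carbonyl carbon to the former acetyl methyl carbon, so that CO ends up between C1 of ring B and the central CH2. The closest known reaction type is the palladium-catalysed carbonylative α-arylation of aryl methyl ketones with aryl iodides, which gives 1,3-diketones. No ring is closed and no stereocentre is created. The step needs acylation to win over direct α-arylation and over O-acylation: the CO atmosphere, the chelating ligand and the para-silyloxy donor favour the aroyl complex before the enolate arrives, and the ketone has a single enolisable methyl group that binds palladium through carbon. The second equivalent of 11 deprotonates the diketone at once to the chelated diketonate 12, which is not acylated again, and the unsymmetrical diketone is fixed because only ring B carries iodine. The triisopropylsilyl groups are chosen to resist transfer of the ortho silyl group to the enolate oxygen, and the prenyl alkenes are inert in this acid-free medium.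

**Step 6**
Reactants: 13 tris(triisopropylsilyl) ether of glycyrdione A
Product: 14 glycyrdione A, 1-[2,4-dihydroxy-5-(3-methylbut-2-en-1-yl)phenyl]-3-[4-hydroxy-3-(3-methylbut-2-en-1-yl)phenyl]propane-1,3-dione
Conditions: Bu4NF (3.5 equiv), AcOH (3.5 equiv), THF, 0 °C to rt
Reagents that add atoms: none
Why: Fluoride cleaves the three aryl Si–O bonds (fluoride-mediated desilylation), and the acetic acid buffer keeps phenols and diketone protonated, so neither retro-Claisen cleavage, nor flavone formation from the 2-hydroxyphenyl diketone, nor acid-induced chroman closure of the ortho-prenylphenols should occur.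

**Compound list**
1 | 4-iodophenol | Oc1ccc(I)cc1 | starting material
2 | prenyl bromide (1-bromo-3-methylbut-2-ene) | CC(C)=CCBr | starting material
3 | sodium 4-iodophenoxide | [Na+].[O-]c1ccc(I)cc1 | intermediate (not isolated)
4 | 4-iodo-2-(3-methylbut-2-en-1-yl)phenol | CC(C)=CCc1cc(I)ccc1O | intermediate
5 | triisopropyl[4-iodo-2-(3-methylbut-2-en-1-yl)phenoxy]silane | CC(C)=CCc1cc(I)ccc1O[Si](C(C)C)(C(C)C)C(C)C | intermediate
6 | 1-(5-bromo-2,4-dihydroxyphenyl)ethanone | CC(=O)c1cc(Br)c(O)cc1O | starting material
7 | 1-[5-bromo-2,4-bis(triisopropylsilyloxy)phenyl]ethanone | CC(=O)c1cc(Br)c(O[Si](C(C)C)(C(C)C)C(C)C)cc1O[Si](C(C)C)(C(C)C)C(C)C | intermediate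
8 | tributyl(3-methylbut-2-en-1-yl)stannane | CCCC[Sn](CCCC)(CCCC)CC=C(C)C | starting material
9 | 1-[5-(3-methylbut-2-en-1-yl)-2,4-bis(triisopropylsilyloxy)phenyl]ethanone | CC(=O)c1cc(CC=C(C)C)c(O[Si](C(C)C)(C(C)C)C(C)C)cc1O[Si](C(C)C)(C(C)C)C(C)C | intermediate
10 | carbon monoxide | [C-]#[O+] | starting material
11 | sodium enolate of ketone 9 | [Na+].C=C([O-])c1cc(CC=C(C)C)c(O[Si](C(C)C)(C(C)C)C(C)C)cc1O[Si](C(C)C)(C(C)C)C(C)C | intermediate (not isolated)
12 | sodium enolate of diketone 13 (one resonance form) | [Na+].CC(C)=CCc1cc(C(=O)C=C([O-])c2cc(CC=C(C)C)c(O[Si](C(C)C)(C(C)C)C(C)C)cc2O[Si](C(C)C)(C(C)C)C(C)C)ccc1O[Si](C(C)C)(C(C)C)C(C)C | intermediate (not isolated)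
13 | tris(triisopropylsilyl) ether of glycyrdione A | CC(C)=CCc1cc(C(=O)CC(=O)c2cc(CC=C(C)C)c(O[Si](C(C)C)(C(C)C)C(C)C)cc2O[Si](C(C)C)(C(C)C)C(C)C)ccc1O[Si](C(C)C)(C(C)C)C(C)C | intermediate
14 | glycyrdione A | CC(C)=CCc1cc(C(=O)CC(=O)c2cc(CC=C(C)C)c(O)cc2O)ccc1O | target

**Total step count:** 6
**Longest linear sequence:** 4 steps (steps 1, 2, 5, 6 or steps 3, 4, 5, 6)

**Steps most likely to fail**

1. Step 5 (key step). Two processes could stall it. On warming, the ortho triisopropylsilyl group may shift from the phenol oxygen to the enolate oxygen of 11, which removes the nucleophile. Alternatively the enolate may reach palladium before CO has inserted, so that direct α-arylation takes over. The fallback is an acylation by soft enolisation, without palladium and without strong base. Setting out from iodide 5, iodine–magnesium exchange with i-PrMgCl·LiCl in THF at 0 °C and quenching with CO2 should give 3-(3-methylbut-2-en-1-yl)-4-(triisopropylsilyloxy)benzoic acid F1. Condensation with 1H-benzotriazole and dicyclohexylcarbodiimide in CH2Cl2 should give (1H-benzotriazol-1-yl)[3-(3-methylbut-2-en-1-yl)-4-(triisopropylsilyloxy)phenyl]methanone F2. F2 would then acylate ketone 9 at carbon with MgBr2·OEt2 and i-Pr2NEt in CH2Cl2 at rt, where the ketone is enolised only transiently as a magnesium chelate, and the route is rejoined at 13.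

2. Step 4. Allylic transposition at palladium may send part of the material through the dimethyl-substituted allyl terminus, giving the 1,1-dimethylallyl isomer, which would be hard to separate. The fallback sets out from bromide 7. Stille coupling with allyltributylstannane (Pd(PPh3)4, toluene, 100 °C), whose two allyl termini are equivalent, should give 1-[5-allyl-2,4-bis(triisopropylsilyloxy)phenyl]ethanone F3. Cross-metathesis of F3 with 2-methylbut-2-ene (second-generation Grubbs catalyst, CH2Cl2, 40 °C) would turn the terminal alkene into the prenyl alkene and return to the route at 9.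

3. Step 1. Alkylation at oxygen instead of the ortho carbon, and a second prenylation at C6, may leave little mono-C-prenylated phenol. The fallback sets out from 1. O-Allylation (allyl bromide, K2CO3, acetone, reflux) should give 1-iodo-4-(prop-2-en-1-yloxy)benzene F4. Aromatic Claisen rearrangement (N,N-diethylaniline, 190 °C) can deliver the allyl group only to the ortho carbon and should give 2-allyl-4-iodophenol F5. Cross-metathesis with 2-methylbut-2-ene (second-generation Grubbs catalyst, CH2Cl2, 40 °C) would give 4, where the route is rejoined.

**Further compounds**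
F1 | step 5 | 3-(3-methylbut-2-en-1-yl)-4-(triisopropylsilyloxy)benzoic acid | CC(C)=CCc1cc(C(=O)O)ccc1O[Si](C(C)C)(C(C)C)C(C)C
F2 | step 5 | (1H-benzotriazol-1-yl)[3-(3-methylbut-2-en-1-yl)-4-(triisopropylsilyloxy)phenyl]methanone | CC(C)=CCc1cc(C(=O)n2nnc3ccccc32)ccc1O[Si](C(C)C)(C(C)C)C(C)C
F3 | step 4 | 1-[5-allyl-2,4-bis(triisopropylsilyloxy)phenyl]ethanone | CC(=O)c1cc(CC=C)c(O[Si](C(C)C)(C(C)C)C(C)C)cc1O[Si](C(C)C)(C(C)C)C(C)C
F4 | step 1 | 1-iodo-4-(prop-2-en-1-yloxy)benzene | C=CCOc1ccc(I)cc1
F5 | step 1 | 2-allyl-4-iodophenol | C=CCc1cc(I)ccc1O
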